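**Strategy.** The cyclohexadienone ring (the carbocycle carrying the quaternary methyl/geranyl carbon, the acetyl group and the methylene bridge) is disconnected at the bond between its acetyl-bearing carbon and the ring carbonyl next to the bridge carbon. Moving that acyl carbon onto the enol oxygen of the adjacent 1,3-diketone gives an isomer, enol δ-lactone 17, a 6-(2-oxopropylidene)-5,6-dihydropyran-2-one that already holds the chromene, the bridge and the stereocentre. The key step assembles 17 from two halves and, in the same flask, turns it inside out: base-induced opening to an acylketene and C-acylation of the diketone enolate close the carbocycle. The feature exploited is the ring's 2-acyl-1,3-dione (β-triketone) array, whose acidity is the thermodynamic sink.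

Key step: step 5

Assumption: pyranone 9 is taken as a catalogue compound, the ligand in step 3 is defined as the enantiomer that delivers the (S)-centre, and all CIP descriptors refer to the tautomers drawn.

Step 1
Reactants: 1 1-(2,4,6-trihydroxyphenyl)butan-1-one; 2 3-methylbut-2-enal
Product: 3 1-(5,7-dihydroxy-2,2-dimethyl-2H-chromen-8-yl)butan-1-one
Conditions: ethylenediammonium diacetate (20 mol%), toluene, 80 °C
Reagents that add atoms: 3-methylbut-2-enal 2, CC(C)=CC=O
Why: Knoevenagel-type condensation at a free ring carbon followed by 6π-oxa-electrocyclisation of the resulting dienone should build the 2,2-dimethyl-2H-chromene, closure through the oxygen next to the acyl group giving 3, while the 6-acyl regioisomer expected as a co-product is removed by chromatography.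

Step 2
Reactants: 3 1-(5,7-dihydroxy-2,2-dimethyl-2H-chromen-8-yl)butan-1-one; 4 formaldehyde; 5 dimethylamine; 6 iodomethane
Product: 8 [(8-butanoyl-5,7-dihydroxy-2,2-dimethyl-2H-chromen-6-yl)methyl]trimethylammonium iodide, via Mannich base 7 (not isolated)
Conditions: 37% aq. CH2O, 40% aq. Me2NH, EtOH, 0 °C to rt; concentrate; then MeI, acetone, 0 °C to rt
Reagents that add atoms: formaldehyde 4, C=O; dimethylamine 5, CNC; iodomethane 6, CI
Why: Mannich aminomethylation should occur at C6, the only unsubstituted position of the phloroglucinol ring, and the benzylic amine is then quaternised without base (Menshutkin reaction) so that the phenols stay unmethylated and a bench-stable o-quinone methide precursor results.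

Step 3
Reactants: 9 4-hydroxy-3,6-dimethyl-2H-pyran-2-one; 10 geranyl acetate [(2E)-3,7-dimethylocta-2,6-dien-1-yl acetate]
Product: 11 (3S)-3-[(2E)-3,7-dimethylocta-2,6-dien-1-yl]-3,6-dimethyl-2H-pyran-2,4(3H)-dione
Conditions: Pd2(dba)3·CHCl3 (2.5 mol%), trans-N,N'-bis(2-diphenylphosphinobenzoyl)-1,2-diaminocyclohexane (7.5 mol%, whichever enantiomer leads to (3S)-11), Et3N (1.2 equiv), CH2Cl2, 0 °C to rt
Reagents that add atoms: geranyl acetate 10, CC(=O)OC/C=C(\C)CCC=C(C)C
Why: In this asymmetric Tsuji–Trost allylic alkylation the zerovalent palladium/diphosphine complex ionises the allylic acetate and the soft oxidopyranone should attack the unsubstituted allyl terminus through C3 (dearomatising C-allylation, E-alkene retained), the chiral pocket selecting one face of the planar nucleophile so that the quaternary (S)-centre is set here.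

Step 4
Reactants: 11 (3S)-3-geranyl-3,6-dimethyl-2H-pyran-2,4(3H)-dione; 12 Meldrum's acid (2,2-dimethyl-1,3-dioxane-4,6-dione)
Product: 15 (5S,6Z)-5-[(2E)-3,7-dimethylocta-2,6-dien-1-yl]-5-methyl-6-(2-oxopropylidene)dihydro-2H-pyran-2,4(3H)-dione, via acyl Meldrum's acid 13 (not isolated), via acylketene 14 (not isolated)
Conditions: DMAP (2 equiv), CH2Cl2, 0 °C to rt; cold 1 M HCl wash; then toluene, 90 °C
Reagents that add atoms: Meldrum's acid 12, CC1(C)OC(=O)CC(=O)O1
Why: DMAP should open the enol lactone at its lactone carbonyl (the diketone enolate is the leaving group) and pass the acyl group to the carbon of the Meldrum's acid anion, as diketene acetoacetylates Meldrum's acid, and on heating 13 should lose acetone and CO2 to acylketene 14, which the diketone enol oxygen traps (6-exo-dig O-acylation, the thermolytic route to 4-hydroxy-2-pyranones) to give 15 with the stereocentre untouched.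

Step 5
Reactants: 8 [(8-butanoyl-5,7-dihydroxy-2,2-dimethyl-2H-chromen-6-yl)methyl]trimethylammonium iodide; 15 (5S,6Z)-5-geranyl-5-methyl-6-(2-oxopropylidene)dihydro-2H-pyran-2,4(3H)-dione
Product: 19 (4R)-6-acetyl-2-[(8-butanoyl-5,7-dihydroxy-2,2-dimethyl-2H-chromen-6-yl)methyl]-4-[(2E)-3,7-dimethylocta-2,6-dien-1-yl]-3,5-dihydroxy-4-methylcyclohexa-2,5-dien-1-one (CNP0152509.1), via o-quinone methide 16 (not isolated), via bridged enol lactone 17 (not isolated), via acylketene 18 (not isolated)
Conditions: Et3N (3 equiv), DMAP (10 mol%), dry MeCN, 0 °C to rt; then 60 °C; 1 M HCl work-up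
Reagents that add atoms: none
Why: Et3N converts 8 into its phenoxide, which loses NMe3 to give o-quinone methide 16, and the enolate of 15 adds through C3 (Michael addition) to give the fully assembled enol lactone 17 at or below room temperature. On warming, the enolate of 17 should expel the enol-ester oxygen (E1cB) to give acylketene 18 paired with the 1,3-diketone enolate, whose central carbon attacks the ketene carbon in a 6-(enolendo)-exo-dig C-acylation that closes the carbocycle as the last ring of the skeleton. The closest known reaction types are the amine- or cyanide-catalysed rearrangement of 1,3-dione enol esters to 2-acyl-1,3-diones and the alkylidene-lactone to cyclic 1,3-dione rearrangement. No stereocentre is formed: the quaternary carbon set in step 3 is a spectator because none of its four bonds is touched, and the bridge-bearing ring carbon ends as an enol carbon. The step needs C- over O-acylation and needs the bridge to form before the acyl shift; O-acyl isomers (17 itself or the aryl ester formed by the neighbouring phenoxide) can return to 18 by E1cB whereas the β-triketone product is deprotonated irreversibly, and the staged temperature lets the fast capture of 16 precede ketene formation. Only the central diketone carbon can reach the ketene through a six-membered transition state, the tertiary amines present cannot be acylated, and water is excluded so that no β-keto acid can form and decarboxylate.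

**Compound list**

1 | 1-(2,4,6-trihydroxyphenyl)butan-1-one | CCCC(=O)c1c(O)cc(O)cc1O | starting material
2 | 3-methylbut-2-enal | CC(C)=CC=O | starting material
3 | 1-(5,7-dihydroxy-2,2-dimethyl-2H-chromen-8-yl)butan-1-one | CCCC(=O)c1c(O)cc(O)c2c1OC(C)(C)C=C2 | intermediate
4 | formaldehyde | C=O | starting material
5 | dimethylamine | CNC | starting material
6 | iodomethane | CI | starting material
7 | 1-[6-(dimethylaminomethyl)-5,7-dihydroxy-2,2-dimethyl-2H-chromen-8-yl]butan-1-one (Mannich base, formed in situ) | CCCC(=O)c1c(O)c(CN(C)C)c(O)c2c1OC(C)(C)C=C2 | intermediate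
8 | [(8-butanoyl-5,7-dihydroxy-2,2-dimethyl-2H-chromen-6-yl)methyl]trimethylammonium iodide | CCCC(=O)c1c(O)c(C[N+](C)(C)C)c(O)c2c1OC(C)(C)C=C2.[I-] | intermediate
9 | 4-hydroxy-3,6-dimethyl-2H-pyran-2-one | CC1=CC(O)=C(C)C(=O)O1 | starting material
10 | geranyl acetate, (2E)-3,7-dimethylocta-2,6-dien-1-yl acetate | CC(=O)OC/C=C(\C)CCC=C(C)C | starting material
11 | (3S)-3-[(2E)-3,7-dimethylocta-2,6-dien-1-yl]-3,6-dimethyl-2H-pyran-2,4(3H)-dione | CC1=CC(=O)[C@](C)(C/C=C(\C)CCC=C(C)C)C(=O)O1 | intermediate
12 | Meldrum's acid, 2,2-dimethyl-1,3-dioxane-4,6-dione | CC1(C)OC(=O)CC(=O)O1 | starting material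
13 | 5-[(2R)-2-geranyl-1-hydroxy-2-methyl-3,5-dioxohexylidene]-2,2-dimethyl-1,3-dioxane-4,6-dione (acyl Meldrum's acid, formed in situ) | CC(=O)CC(=O)[C@](C)(C/C=C(\C)CCC=C(C)C)C(O)=C1C(=O)OC(C)(C)OC1=O | intermediate
14 | (4S)-4-geranyl-4-methyl-3,5,7-trioxooct-1-en-1-one (acylketene, formed in situ) | CC(=O)CC(=O)[C@](C)(C/C=C(\C)CCC=C(C)C)C(=O)C=C=O | intermediate
15 | (5S,6Z)-5-[(2E)-3,7-dimethylocta-2,6-dien-1-yl]-5-methyl-6-(2-oxopropylidene)dihydro-2H-pyran-2,4(3H)-dione | CC(=O)/C=C1\OC(=O)CC(=O)[C@@]1(C)C/C=C(\C)CCC=C(C)C | intermediate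
16 | 8-butanoyl-7-hydroxy-2,2-dimethyl-6-methylidene-2H-chromen-5(6H)-one (o-quinone methide, formed in situ) | CCCC(=O)C1=C(O)C(=C)C(=O)C2=C1OC(C)(C)C=C2 | intermediate
17 | (5R,6Z)-3-[(8-butanoyl-5,7-dihydroxy-2,2-dimethyl-2H-chromen-6-yl)methyl]-5-geranyl-4-hydroxy-5-methyl-6-(2-oxopropylidene)-5,6-dihydro-2H-pyran-2-one (bridged enol lactone, formed in situ) | CC(=O)/C=C1\OC(=O)C(Cc2c(O)c3C=CC(C)(C)Oc3c(C(=O)CCC)c2O)=C(O)[C@@]1(C)C/C=C(\C)CCC=C(C)C | intermediate
18 | (4S)-2-[(8-butanoyl-5,7-dihydroxy-2,2-dimethyl-2H-chromen-6-yl)methyl]-4-geranyl-4-methyl-3,5,7-trioxooct-1-en-1-one (acylketene, formed in situ) | CC(=O)CC(=O)[C@](C)(C/C=C(\C)CCC=C(C)C)C(=O)C(Cc1c(O)c2C=CC(C)(C)Oc2c(C(=O)CCC)c1O)=C=O | intermediate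
19 | (4R)-6-acetyl-2-[(8-butanoyl-5,7-dihydroxy-2,2-dimethyl-2H-chromen-6-yl)methyl]-4-[(2E)-3,7-dimethylocta-2,6-dien-1-yl]-3,5-dihydroxy-4-methylcyclohexa-2,5-dien-1-one (CNP0152509.1) | CCCC(=O)c1c(O)c(CC2=C(O)[C@@](C)(C/C=C(\C)CCC=C(C)C)C(O)=C(C(C)=O)C2=O)c(O)c2c1OC(C)(C)C=C2 | target

**Count.** Total: 5 steps. Longest linear sequence: 3 steps (9 → 11 → 15 → 19, or 1 → 3 → 8 → 19).

**Steps most likely to fail**

Step 5 (key step). The ketene/enolate pair may return to oxygen faster than it forms the C–C bond, so that the mixture idles among O-acyl isomers. The quinone methide may also oligomerise or alkylate C3 twice before the acyl shift. Fallback, setting out from 17 and coming back at 19: the union is run alone at 0 °C and quenched with cold dilute acid so that 17 is isolated. Heating 17 in MeOH with Et3N should trap the acylketene with the solvent as methyl (4S)-2-[(8-butanoyl-5,7-dihydroxy-2,2-dimethyl-2H-chromen-6-yl)methyl]-4-geranyl-4-methyl-3,5,7-trioxooctanoate F1. Mg(OMe)2 in MeOH at reflux should then close the ring by the chelation-templated Claisen condensation known for triketo esters (the biomimetic acylphloroglucinol closure), giving 19; both ketones flanking the quaternary carbon are held as enolates, which guards against retro-Claisen cleavage.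

Step 3. Facial selection on the nearly symmetric oxidopyranone may be poor (low ee), and branched or O-allyl products are a second leak. Fallback: the stereocentre is built on an acyclic malonate and the pyrandione is closed afterwards. This fallback consumes no numbered intermediate; it replaces 9 and 10 by purchased mono-tert-butyl 2-methylmalonate, diphenylmethanol and geranyl bromide, and comes back at compound 11.
- Esterification (DCC, DMAP cat., CH2Cl2) should give tert-butyl diphenylmethyl 2-methylmalonate F2.
- Alkylation with geranyl bromide under phase-transfer catalysis by a chiral N-spiro binaphthyl quaternary ammonium bromide (50% aq. KOH, toluene, −40 °C), the established enantioselective α-alkylation of this malonate class, should give tert-butyl diphenylmethyl (S)-2-geranyl-2-methylmalonate F3.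
- KOH in MeOH should cleave only the diphenylmethyl ester to give (S)-2-(tert-butoxycarbonyl)-2-methyl-geranylacetic acid F4.
- 1-Chloro-N,N,2-trimethyl-1-propenylamine should give the acid chloride F5 under neutral conditions.
- Excess lithium enolate of acetone (LiN(SiMe3)2, THF, −78 °C) should convert it into tert-butyl (S)-2-geranyl-2-methyl-3,5-dioxohexanoate F6.
- TMSOTf/2,6-lutidine should remove the tert-butyl group without exposing the geranyl chain to strong protic acid, giving (S)-2-geranyl-2-methyl-3,5-dioxohexanoic acid F7, which is kept cold.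
- 1,1'-Carbonyldiimidazole in THF should close the enol lactone to 11.

Step 4. The hindered lactone carbonyl may resist acyl transfer, or the soft carbon nucleophile may add at C6 of the vinylogous anhydride instead. Fallback, setting out from 11 and coming back at 15: a crossed Claisen ring-opening with the lithium enolate of tert-butyl acetate (LiN(iPr)2, THF, −78 °C, 3 equiv) should give tert-butyl (4S)-4-geranyl-4-methyl-3,5,7-trioxooctanoate F8. Heating F8 in toluene at 110 °C, the standard thermolysis of tert-butyl β-keto esters, should generate the same acylketene 14, which closes to 15.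

**Further compounds**

F1 | step 5 | methyl (4S)-2-[(8-butanoyl-5,7-dihydroxy-2,2-dimethyl-2H-chromen-6-yl)methyl]-4-geranyl-4-methyl-3,5,7-trioxooctanoate (epimers at C2) | COC(=O)C(Cc1c(O)c2C=CC(C)(C)Oc2c(C(=O)CCC)c1O)C(=O)[C@@](C)(C/C=C(\C)CCC=C(C)C)C(=O)CC(C)=O
F2 | step 3 | tert-butyl diphenylmethyl 2-methylmalonate | CC(C(=O)OC(C)(C)C)C(=O)OC(c1ccccc1)c1ccccc1
F3 | step 3 | tert-butyl diphenylmethyl (S)-2-geranyl-2-methylmalonate | CC(C)(C)OC(=O)[C@@](C)(C/C=C(\C)CCC=C(C)C)C(=O)OC(c1ccccc1)c1ccccc1
F4 | step 3 | (2S,4E)-2-(tert-butoxycarbonyl)-2,5,9-trimethyldeca-4,8-dienoic acid | CC(C)(C)OC(=O)[C@@](C)(C/C=C(\C)CCC=C(C)C)C(=O)O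
F5 | step 3 | tert-butyl (2R,4E)-2-(chlorocarbonyl)-2,5,9-trimethyldeca-4,8-dienoate | CC(C)(C)OC(=O)[C@@](C)(C/C=C(\C)CCC=C(C)C)C(Cl)=O
F6 | step 3 | tert-butyl (S)-2-geranyl-2-methyl-3,5-dioxohexanoate | CC(=O)CC(=O)[C@](C)(C/C=C(\C)CCC=C(C)C)C(=O)OC(C)(C)C
F7 | step 3 | (S)-2-geranyl-2-methyl-3,5-dioxohexanoic acid | CC(=O)CC(=O)[C@](C)(C/C=C(\C)CCC=C(C)C)C(=O)O
F8 | step 4 | tert-butyl (4S)-4-geranyl-4-methyl-3,5,7-trioxooctanoate | CC(C)(C)OC(=O)CC(=O)[C@@](C)(C/C=C(\C)CCC=C(C)C)C(=O)CC(C)=O
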